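(All runs were generated by integration with made-up constants.)

4 questions wait on this bench. South-west, north and north-east hold substrate and partner, closed, and you will read target at the end.

| flask | substrate | partner | temperature | remark | time |
|---|---|---|---|---|---|
| green | 0.12 M | 1.1 equiv | −5 °C | run made earlier |  |
| violet | 0.17 M | 1.1 equiv | 17 °C | run made earlier |  |
| south-west | 0.23 M | 1.10 equiv | 5 °C |  | 4.0 d |
| north | 0.23 M | 1.10 equiv | −15 °C |  | 4.0 d |
| north-east | 0.23 M | 1.10 equiv | 25 °C |  | 4.0 d |

| green: time / d | green: target / % | violet: time / h | violet: target / % |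
|---|---|---|---|
| 0.500 | 3 | 4.00 | 15 |
| 1.67 | 6 | 15.0 | 28 |
| 2.50 | 9 | 20.0 | 24 |
| 5.00 | 17 | 40.0 | 28 |
| 6.00 | 15 | 48.0 | 26 |

(standard deviation of a reading: 2 percentage points)

- which flask leads in amount of target, in percent of the substrate charged ("all alike" within 1.5 percentage points) (south-west / north / north-east / all alike)
- how much target is there at the end, in percent of the substrate charged: south-west
- how much target is there at the end, in percent of the substrate charged: north
- how much target is there at the end, in percent of the substrate charged: north-east



Ask the end first, then the approach. Violet reads 28% at 15.0 h and 26% at 48.0 h, so its readings level off within their scatter. Green reads 9% at 2.50 d and 17% at 5.00 d, so it is still rising.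

Let a be the substrate charge and e the equivalents of partner. In the initial-rate stretch, the target fraction y grows as k·e·a·t, with k the apparent rate constant, so a reading on the rise gives k:

k(green) = y/(e·a·t) = 0.258 L mol⁻¹ d⁻¹

k(violet) = 4.81 L mol⁻¹ d⁻¹

apparent activation energy E = 86.1 kJ mol⁻¹

The rise number θ = k·e·a·t is the target fraction if the starting rate simply held.

θ(north) = 0.0584

θ(south-west) = 1.04

θ(north-east) = 12.7

When you come, north will still be on its early rise, so I expect about 5.84% there. North-east will be past its rise, and I put it near or below violet's late readings. South-west, at θ = 1.04, stands between them. Don't warm north to hurry it: that changes k, and with it θ.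

The forecast gives south-west the lead, with 40% there, 5.5% in north and 24% in north-east, where it says “so it reaches equilibrium”.

The flasks give 31.2% in south-west, 8.41% in north and 15.3% in north-east.

    substrate + partner → target (k = 1.78 × 10⁻⁴ L mol⁻¹ s⁻¹, Ea = 80.0 kJ mol⁻¹)
    substrate + partner → isomer of the product A (k = 1.15 × 10⁻⁴ L mol⁻¹ s⁻¹, Ea = 69.0 kJ mol⁻¹)
    substrate + partner → second isomer (k = 1.13 × 10⁻⁵ L mol⁻¹ s⁻¹, Ea = 88.0 kJ mol⁻¹)
    target ⇌ isomer of the product B (K = 2.20, k = 1.17 × 10⁻⁵ s⁻¹, Ea = 91.0 kJ mol⁻¹, ΔH = −25.0 kJ mol⁻¹)
    partner → decomposed reagent (k = 1.08 × 10⁻⁵ s⁻¹, Ea = 97.0 kJ mol⁻¹)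
    (constants at 25 °C)

South-west and north-east fell below the forecast by 8.8 percentage points and 8.7 points. North stayed on its rise, with 80% of the substrate free and 8.41% target against θ = 5.84%. At its start, substrate went to isomer of the product A 1.3 times as fast as to target (a selectivity factor), and at the end north holds 10.9% of that isomer, more than target. A neighbour of north with 1.90 equiv of partner has θ = 0.101, so scaling north's result gives 14.5%; the computed value is 13.5%.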